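**Retrosynthetic overview**

1. Numbering: ring B is C1(aryl)–C2(C9H2OH)–C3(CHO)=C4–C4a–C8a and ring A is C4a–C5–C6–C7(OH)–C8(OMe)–C8a. The strategy rests on ring A: C7–OH and C8–OMe sit side by side and are followed directly by the fusion carbons C8a and C4a. This edge is a furan (C4a, C5, C6, C7 and its oxygen) that has taken up a methoxyalkyne (C8, C8a) and kept its oxygen on C7.
2. Last disconnection: the C9–O silyl ether. Key disconnection: C4a–C8a and C7–C8, by an intramolecular furan/alkynyl ether Diels–Alder reaction and bridge opening, so that rings B and A form together from (E)-enal 21.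
3. C3=C4 comes from a crossed aldol condensation with furfural, C2–C3 from an Evans alkylation with tert-butyl bromoacetate, and C1–C8a from an auxiliary-directed 1,4-alkynylation of N-cinnamoyl oxazolidinone 4 with the alane of methoxyacetylene.
4. Ring order: the dimethoxyphenyl ring and the furan are bought; ring B and ring A close in step 9, after both stereocentres (C1, C2) are in place.

Key step: step 9

Remark: 3,4-dimethoxycinnamic acid is taken as the commercial starting material (it is the Knoevenagel–Doebner product of 3,4-dimethoxybenzaldehyde).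
Remark: from 11 to 21 the alkynyl ether is kept away from protic and Lewis acids (buffered work-ups, Et3N-deactivated silica); free carboxylic acids are avoided throughout because they add to alkynyl ethers.
Remark: vitekwangin B is taken as the open hydroxy aldehyde of the given SMILES.

**Route**

Step 1
Reactants: 1 (E)-3,4-dimethoxycinnamic acid; 2 (S)-4-benzyl-1,3-oxazolidin-2-one
Product: 4 (S)-4-benzyl-3-[(E)-3-(3,4-dimethoxyphenyl)prop-2-enoyl]-1,3-oxazolidin-2-one, via mixed pivalic anhydride 3 (not isolated)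
Conditions: t-BuCOCl, Et3N, THF, −20 °C; then 2, LiCl, rt
Reagents that add atoms: none
Why: N-acylation of the oxazolidinone through a mixed anhydride is the standard entry to N-enoyl imides and leaves the (E)-alkene untouched.

Step 2
Reactants: 5 chloroacetaldehyde dimethyl acetal
Product: 7 methoxyacetylene, via sodium methoxyacetylide 6 (not isolated)
Conditions: NaNH2 (3 equiv), liq. NH3, −33 °C; then sat. aq. NaCl, −20 °C; distil into a cold Et2O trap
Reagents that add atoms: none
Why: twofold base-induced elimination (methanol, then HCl) from an α-chloro acetal is the classical preparation of alkoxyacetylenes, and the acetylide is protonated on aqueous quench.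

Step 3
Reactants: 4 (S)-4-benzyl-3-[(E)-3-(3,4-dimethoxyphenyl)prop-2-enoyl]-1,3-oxazolidin-2-one; 7 methoxyacetylene
Product: 11 (S)-4-benzyl-3-[(3S)-3-(3,4-dimethoxyphenyl)-5-methoxypent-4-ynoyl]-1,3-oxazolidin-2-one, via lithium methoxyacetylide 8 (not isolated), via dimethyl(methoxyethynyl)alane 9 (not isolated), via aluminium enolate 10 (not isolated)
Conditions: 7, n-BuLi, Et2O, −78 °C; Me2AlCl, → 0 °C; add to 4 + Me2AlCl (1.1 equiv), CH2Cl2, −78 → −20 °C; aq. KNaC4H4O6, NaHCO3
Reagents that add atoms: none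
Why: conjugate addition of an organoaluminium reagent to an aluminium-chelated N-enoyl oxazolidinone (1,4-alkynylation with a dialkylalkynylalane): in the syn-s-cis chelate the alkynyl group, whose aluminium-bearing carbon is made strongly nucleophilic by the methoxy group, is transferred in preference to methyl to the β-carbon on the face remote from the benzyl group, which sets C1 (3S in 11, 1S in the target).

Step 4
Reactants: 11 (S)-4-benzyl-3-[(3S)-3-(3,4-dimethoxyphenyl)-5-methoxypent-4-ynoyl]-1,3-oxazolidin-2-one; 12 tert-butyl bromoacetate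
Product: 14 tert-butyl (3S,4S)-3-{[(4S)-4-benzyl-2-oxo-1,3-oxazolidin-3-yl]carbonyl}-4-(3,4-dimethoxyphenyl)-6-methoxyhex-5-ynoate, via sodium enolate 13 (not isolated)
Conditions: NaN(SiMe3)2 (1.05 equiv), THF, −78 °C; then 12 (3 equiv), −78 → −45 °C; pH 7 buffer
Reagents that add atoms: none
Why: Evans alkylation, in which the chelated (Z)-enolate 13 takes the reactive α-bromo ester on the face remote from the benzyl group; this sets C2 (3S in 14, 2R in the target) so that the aryl group and C9 end up trans on ring B.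

Step 5
Reactants: 14 tert-butyl (3S,4S)-3-{[(4S)-4-benzyl-2-oxo-1,3-oxazolidin-3-yl]carbonyl}-4-(3,4-dimethoxyphenyl)-6-methoxyhex-5-ynoate
Product: 15 tert-butyl (3S,4S)-4-(3,4-dimethoxyphenyl)-3-(hydroxymethyl)-6-methoxyhex-5-ynoate
Conditions: LiBH4, MeOH (1 equiv), THF, 0 °C; aq. NaOH
Reagents that add atoms: none
Why: reductive cleavage of the imide with LiBH4 is chemoselective for the exocyclic imide carbonyl over a tert-butyl ester at 0 °C, sets no acid free, and returns the auxiliary.

Step 6
Reactants: 15 tert-butyl (3S,4S)-4-(3,4-dimethoxyphenyl)-3-(hydroxymethyl)-6-methoxyhex-5-ynoate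
Product: 16 tert-butyl (3S,4S)-3-{[(tert-butyldimethylsilyl)oxy]methyl}-4-(3,4-dimethoxyphenyl)-6-methoxyhex-5-ynoate
Conditions: TBSCl, imidazole, CH2Cl2, 0 °C → rt
Reagents that add atoms: tert-butyldimethylsilyl chloride, C[Si](C)(Cl)C(C)(C)C
Why: silylation of a primary alcohol under imidazole-buffered conditions is routine, is tolerated by the alkynyl ether, and blocks lactonisation onto the ester.

Step 7
Reactants: 16 tert-butyl (3S,4S)-3-{[(tert-butyldimethylsilyl)oxy]methyl}-4-(3,4-dimethoxyphenyl)-6-methoxyhex-5-ynoate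
Product: 18 (3S,4S)-3-{[(tert-butyldimethylsilyl)oxy]methyl}-4-(3,4-dimethoxyphenyl)-6-methoxyhex-5-ynal, via aluminium hemiacetal 17 (not isolated)
Conditions: i-Bu2AlH (1.2 equiv), PhMe, −78 °C; MeOH, then aq. KNaC4H4O6
Reagents that add atoms: none
Why: partial reduction of an ester with i-Bu2AlH stops at the aldehyde because tetrahedral adduct 17 persists at −78 °C and collapses only on work-up, and alkynes are not hydroaluminated at this temperature.

Step 8
Reactants: 18 (3S,4S)-3-{[(tert-butyldimethylsilyl)oxy]methyl}-4-(3,4-dimethoxyphenyl)-6-methoxyhex-5-ynal; 19 furfural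
Product: 21 (2E,3R,4S)-3-{[(tert-butyldimethylsilyl)oxy]methyl}-4-(3,4-dimethoxyphenyl)-2-(furan-2-ylmethylidene)-6-methoxyhex-5-ynal, via aldol adduct 20 (not isolated)
Conditions: 19 (5 equiv), KOH (0.3 equiv), MeOH, 0 °C → rt, slow addition of 18
Reagents that add atoms: none
Why: crossed aldol (Claisen–Schmidt) condensation with an excess of a non-enolisable aldehyde, in which E1cB dehydration of 20 gives the thermodynamically preferred (E)-enal with the furyl group cis to C2; the alkynyl ether and silyl ether tolerate dilute methanolic hydroxide, and neither C1 nor C2 bears an acidic hydrogen.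

Step 9
Reactants: 21 (2E,3R,4S)-3-{[(tert-butyldimethylsilyl)oxy]methyl}-4-(3,4-dimethoxyphenyl)-2-(furan-2-ylmethylidene)-6-methoxyhex-5-ynal
Product: 24 (1S,2R)-2-{[(tert-butyldimethylsilyl)oxy]methyl}-1-(3,4-dimethoxyphenyl)-7-hydroxy-8-methoxy-1,2-dihydronaphthalene-3-carbaldehyde, via oxanorbornadiene 22 (not isolated), via zwitterion 23 (not isolated)
Conditions: o-xylene (0.005 M, degassed), BHT, 2,6-lutidine (0.2 equiv), 140 °C, sealed tube
Reagents that add atoms: none
Why: Proposed new method: the furan (C4a, C5, C6, C7 and its oxygen) acts as the 4π partner in a concerted intramolecular [4+2] cycloaddition across the tethered methoxyalkyne, forming C4a–C8a and C7–C8 to give oxanorbornadiene 22; its C4a–O bond then ionises to zwitterion 23, a pentadienyl cation capped as an oxocarbenium ion by the C8 methoxy group, and shift of the C7 hydrogen to oxygen gives the phenol. The closest known reaction type is the intramolecular Diels–Alder reaction of furans with tethered alkynes followed by opening of the 7-oxanorbornadiene to a phenol; an alkynyl ether as the 2π partner is the untested element. Ring B closes as a six-membered ring through the four-atom tether C4–C3–C2–C1, the (E)-alkene placing the furan on the same side as C2, and ring A is the six-membered ring of the cycloadduct itself, aromatised by the bridge opening. No stereocentre is created: C1 and C2 are not touched, and addition to either furan face converges on the same arene. The step needs bridge opening that leaves the oxygen on C7, which the C8 methoxy group secures because only C4a–O cleavage gives an oxygen-stabilised cation and only C7 carries a hydrogen to lose. It also needs the alkynyl ether to react with the furan and not with the formyl group, which acid-free buffered heating at high dilution and the inability of a methyl alkynyl ether to fragment by retro-ene loss of an alkene are meant to secure.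

Step 10
Reactants: 24 (1S,2R)-2-{[(tert-butyldimethylsilyl)oxy]methyl}-1-(3,4-dimethoxyphenyl)-7-hydroxy-8-methoxy-1,2-dihydronaphthalene-3-carbaldehyde
Product: 25 vitekwangin B, (1S,2R)-1-(3,4-dimethoxyphenyl)-7-hydroxy-2-(hydroxymethyl)-8-methoxy-1,2-dihydronaphthalene-3-carbaldehyde
Conditions: HF·pyridine, pyridine, THF, 0 °C → rt
Reagents that add atoms: none
Why: fluoride cleavage of a primary tert-butyldimethylsilyl ether with buffered HF·pyridine should leave the enal, the phenol and both stereocentres untouched.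

**Compound list**

1 | (E)-3,4-dimethoxycinnamic acid | COc1ccc(/C=C/C(=O)O)cc1OC | starting material
2 | (S)-4-benzyl-1,3-oxazolidin-2-one | O=C1N[C@@H](Cc2ccccc2)CO1 | starting material
3 | mixed anhydride of 1 with pivalic acid (not isolated) | COc1ccc(/C=C/C(=O)OC(=O)C(C)(C)C)cc1OC | intermediate
4 | (S)-4-benzyl-3-[(E)-3-(3,4-dimethoxyphenyl)prop-2-enoyl]-1,3-oxazolidin-2-one | COc1ccc(/C=C/C(=O)N2[C@@H](Cc3ccccc3)COC2=O)cc1OC | intermediate
5 | chloroacetaldehyde dimethyl acetal | COC(CCl)OC | starting material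
6 | sodium methoxyacetylide (not isolated) | COC#[C-].[Na+] | intermediate
7 | methoxyacetylene | COC#C | intermediate
8 | lithium methoxyacetylide (not isolated) | [Li]C#COC | intermediate
9 | dimethyl(methoxyethynyl)alane (not isolated) | COC#C[Al](C)C | intermediate
10 | dimethylaluminium (Z)-enolate of 11 (not isolated) | COC#C[C@H](c1ccc(OC)c(OC)c1)/C=C(\O[Al](C)C)N1[C@@H](Cc2ccccc2)COC1=O | intermediate
11 | (S)-4-benzyl-3-[(3S)-3-(3,4-dimethoxyphenyl)-5-methoxypent-4-ynoyl]-1,3-oxazolidin-2-one | COC#C[C@H](c1ccc(OC)c(OC)c1)CC(=O)N1[C@@H](Cc2ccccc2)COC1=O | intermediate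
12 | tert-butyl bromoacetate | CC(C)(C)OC(=O)CBr | starting material
13 | sodium (Z)-enolate of 11 (not isolated) | COC#C[C@H](c1ccc(OC)c(OC)c1)/C=C(\[O-])N1[C@@H](Cc2ccccc2)COC1=O.[Na+] | intermediate
14 | tert-butyl (3S,4S)-3-{[(4S)-4-benzyl-2-oxo-1,3-oxazolidin-3-yl]carbonyl}-4-(3,4-dimethoxyphenyl)-6-methoxyhex-5-ynoate | COC#C[C@H](c1ccc(OC)c(OC)c1)[C@@H](C(=O)N1[C@@H](Cc2ccccc2)COC1=O)CC(=O)OC(C)(C)C | intermediate
15 | tert-butyl (3S,4S)-4-(3,4-dimethoxyphenyl)-3-(hydroxymethyl)-6-methoxyhex-5-ynoate | COC#C[C@H](c1ccc(OC)c(OC)c1)[C@@H](CO)CC(=O)OC(C)(C)C | intermediate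
16 | tert-butyl (3S,4S)-3-{[(tert-butyldimethylsilyl)oxy]methyl}-4-(3,4-dimethoxyphenyl)-6-methoxyhex-5-ynoate | COC#C[C@H](c1ccc(OC)c(OC)c1)[C@@H](CO[Si](C)(C)C(C)(C)C)CC(=O)OC(C)(C)C | intermediate
17 | diisobutylaluminium hemiacetal of 16 (not isolated; hemiacetal carbon unassigned) | COC#C[C@H](c1ccc(OC)c(OC)c1)[C@@H](CO[Si](C)(C)C(C)(C)C)CC(O[Al](CC(C)C)CC(C)C)OC(C)(C)C | intermediate
18 | (3S,4S)-3-{[(tert-butyldimethylsilyl)oxy]methyl}-4-(3,4-dimethoxyphenyl)-6-methoxyhex-5-ynal | COC#C[C@H](c1ccc(OC)c(OC)c1)[C@@H](CO[Si](C)(C)C(C)(C)C)CC=O | intermediate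
19 | furfural | O=Cc1ccco1 | starting material
20 | aldol adduct of 18 and 19 (not isolated; the two new centres unassigned) | COC#C[C@H](c1ccc(OC)c(OC)c1)[C@@H](CO[Si](C)(C)C(C)(C)C)C(C=O)C(O)c1ccco1 | intermediate
21 | (2E,3R,4S)-3-{[(tert-butyldimethylsilyl)oxy]methyl}-4-(3,4-dimethoxyphenyl)-2-(furan-2-ylmethylidene)-6-methoxyhex-5-ynal | COC#C[C@H](c1ccc(OC)c(OC)c1)[C@@H](CO[Si](C)(C)C(C)(C)C)/C(C=O)=C\c1ccco1 | intermediate
22 | oxanorbornadiene cycloadduct, oxygen bridging C4a and C7 (not isolated; bridge face unassigned, both faces converge) | O=CC1=CC23OC(C=C2)C(OC)=C3[C@H](c4ccc(OC)c(OC)c4)[C@H]1CO[Si](C)(C)C(C)(C)C | intermediate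
23 | ring-opened zwitterion, C7 alkoxide and C8 oxocarbenium (not isolated; C7 unassigned) | O=CC1=CC2=C([C@H](c3ccc(OC)c(OC)c3)[C@H]1CO[Si](C)(C)C(C)(C)C)C(=[O+]C)C([O-])C=C2 | intermediate
24 | 9-O-(tert-butyldimethylsilyl)vitekwangin B, (1S,2R)-2-{[(tert-butyldimethylsilyl)oxy]methyl}-1-(3,4-dimethoxyphenyl)-7-hydroxy-8-methoxy-1,2-dihydronaphthalene-3-carbaldehyde | COc1ccc([C@H]2c3c(ccc(O)c3OC)C=C(C=O)[C@@H]2CO[Si](C)(C)C(C)(C)C)cc1OC | intermediate
25 | vitekwangin B, (1S,2R)-1-(3,4-dimethoxyphenyl)-7-hydroxy-2-(hydroxymethyl)-8-methoxy-1,2-dihydronaphthalene-3-carbaldehyde | COc1ccc([C@H]2c3c(ccc(O)c3OC)C=C(C=O)[C@@H]2CO)cc1OC | target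

**Step count and risks**

Total step count: 10. Longest linear sequence: 9 steps (1, 3, 4, 5, 6, 7, 8, 9, 10 from compound 1); step 2 is a side branch that supplies 7.

Steps most likely to fail:

1. Step 9. The cycloaddition may be slower than thermal loss of the alkynyl ether, because the furan has to turn out of conjugation with the enal to reach the alkyne; the alkynyl ether may also add to the formyl group or to the phenol as it forms. Fallback with known chemistry, setting out from 4 and coming back at 24: ring A is taken from vanillin and ring B is closed by an intramolecular aldol condensation. Vanillin is silylated (TBSCl, imidazole) to 4-[(tert-butyldimethylsilyl)oxy]-3-methoxybenzaldehyde F1 and converted (HC(OMe)3, pyridinium p-toluenesulfonate, MeOH) into dimethyl acetal F2. F2 is metalated between its acetal and methoxy groups (s-BuLi, TMEDA, THF, −78 °C; then MgBr2·OEt2, CuBr·SMe2) and added to 4 to give diaryl imide F3, the auxiliary directing C1 as in step 3. Evans alkylation with 12 gives alkylated imide F4, LiBH4 gives alcohol F5, TBSCl gives silyl ether F6 and i-Bu2AlH gives aldehyde F7. Aqueous acetic acid frees the aryl aldehyde to give dialdehyde F8, and KOH in MeOH then closes ring B by aldol condensation between C3 and the aryl formyl carbon (C4) and cleaves the aryl silyl ether, which gives 24.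

2. Step 3. Alkynyl transfer may be incomplete, or facial control poor, if the imide is not held in the aluminium chelate; the Lewis acid may also degrade the alkynyl ether. Fallback, setting out from 7 and coming back at 11: the alkyne is added without a Lewis acid to a doubly activated acceptor and the C1 epimers are separated on the auxiliary. Knoevenagel condensation of 3,4-dimethoxybenzaldehyde with dimethyl malonate (piperidine, AcOH) gives arylidene malonate F9, which takes lithium methoxyacetylide 8 (from 7, n-BuLi) in 1,4-fashion to give racemic malonate F10. Krapcho dealkoxycarbonylation (LiCl, wet DMSO, 120 °C) gives racemic ester F11, and LiOH gives lithium carboxylate F12 without setting the acid free. Pivaloyl chloride gives mixed anhydride F13, and lithiated 2 gives 11 together with its C1 epimer F14, which is removed by chromatography.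

3. Step 8. The enolisable aldehyde may self-condense, dehydration may stop at the aldol stage, or alkene geometry may erode. Fallback, setting out from 16 and coming back at 21: 16 is treated with LiN(i-Pr)2 (THF, −78 °C) and 19 in a directed aldol addition to give β-hydroxy ester F15. Mesylation (MsCl, Et3N) gives mesylate F16, and elimination with DBU gives (E)-enoate F17. i-Bu2AlH gives allylic alcohol F18, and MnO2 oxidises it to 21.

Further compounds
F1 | step 9 | 4-[(tert-butyldimethylsilyl)oxy]-3-methoxybenzaldehyde | COc1cc(C=O)ccc1O[Si](C)(C)C(C)(C)C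
F2 | step 9 | 4-[(tert-butyldimethylsilyl)oxy]-3-methoxybenzaldehyde dimethyl acetal | COc1cc(C(OC)OC)ccc1O[Si](C)(C)C(C)(C)C
F3 | step 9 | (S)-4-benzyl-3-[(3S)-3-{3-[(tert-butyldimethylsilyl)oxy]-6-(dimethoxymethyl)-2-methoxyphenyl}-3-(3,4-dimethoxyphenyl)propanoyl]-1,3-oxazolidin-2-one | COc1c([C@H](c2ccc(OC)c(OC)c2)CC(=O)N2[C@@H](Cc3ccccc3)COC2=O)c(C(OC)OC)ccc1O[Si](C)(C)C(C)(C)C
F4 | step 9 | tert-butyl bromoacetate alkylation product of F3 (imide α-carbon S, benzylic carbon S) | COc1c([C@H](c2ccc(OC)c(OC)c2)[C@@H](C(=O)N2[C@@H](Cc3ccccc3)COC2=O)CC(=O)OC(C)(C)C)c(C(OC)OC)ccc1O[Si](C)(C)C(C)(C)C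
F5 | step 9 | primary alcohol from reductive removal of the auxiliary of F4 | COc1c([C@H](c2ccc(OC)c(OC)c2)[C@@H](CO)CC(=O)OC(C)(C)C)c(C(OC)OC)ccc1O[Si](C)(C)C(C)(C)C
F6 | step 9 | tert-butyldimethylsilyl ether of F5 | COc1c([C@H](c2ccc(OC)c(OC)c2)[C@@H](CO[Si](C)(C)C(C)(C)C)CC(=O)OC(C)(C)C)c(C(OC)OC)ccc1O[Si](C)(C)C(C)(C)C
F7 | step 9 | aldehyde from partial reduction of the tert-butyl ester of F6 | COc1c([C@H](c2ccc(OC)c(OC)c2)[C@@H](CO[Si](C)(C)C(C)(C)C)CC=O)c(C(OC)OC)ccc1O[Si](C)(C)C(C)(C)C
F8 | step 9 | dialdehyde from acetal hydrolysis of F7 | COc1c([C@H](c2ccc(OC)c(OC)c2)[C@@H](CO[Si](C)(C)C(C)(C)C)CC=O)c(C=O)ccc1O[Si](C)(C)C(C)(C)C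
F9 | step 3 | dimethyl 2-(3,4-dimethoxybenzylidene)malonate | COC(=O)C(=Cc1ccc(OC)c(OC)c1)C(=O)OC
F10 | step 3 | racemic dimethyl 2-[1-(3,4-dimethoxyphenyl)-3-methoxyprop-2-yn-1-yl]malonate | COC#CC(c1ccc(OC)c(OC)c1)C(C(=O)OC)C(=O)OC
F11 | step 3 | racemic methyl 3-(3,4-dimethoxyphenyl)-5-methoxypent-4-ynoate | COC#CC(c1ccc(OC)c(OC)c1)CC(=O)OC
F12 | step 3 | racemic lithium 3-(3,4-dimethoxyphenyl)-5-methoxypent-4-ynoate | COC#CC(c1ccc(OC)c(OC)c1)CC(=O)[O-].[Li+]
F13 | step 3 | racemic mixed anhydride of the acid of F12 with pivalic acid | COC#CC(c1ccc(OC)c(OC)c1)CC(=O)OC(=O)C(C)(C)C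
F14 | step 3 | (S)-4-benzyl-3-[(3R)-3-(3,4-dimethoxyphenyl)-5-methoxypent-4-ynoyl]-1,3-oxazolidin-2-one (C1 epimer of 11) | COC#C[C@@H](c1ccc(OC)c(OC)c1)CC(=O)N1[C@@H](Cc2ccccc2)COC1=O
F15 | step 8 | β-hydroxy ester from 16 and furfural (two new centres unassigned) | COC#C[C@H](c1ccc(OC)c(OC)c1)[C@@H](CO[Si](C)(C)C(C)(C)C)C(C(=O)OC(C)(C)C)C(O)c1ccco1
F16 | step 8 | methanesulfonate of F15 | COC#C[C@H](c1ccc(OC)c(OC)c1)[C@@H](CO[Si](C)(C)C(C)(C)C)C(C(=O)OC(C)(C)C)C(OS(C)(=O)=O)c1ccco1
F17 | step 8 | tert-butyl (E)-enoate corresponding to 21 | COC#C[C@H](c1ccc(OC)c(OC)c1)[C@@H](CO[Si](C)(C)C(C)(C)C)/C(C(=O)OC(C)(C)C)=C\c1ccco1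
F18 | step 8 | (E)-allylic alcohol corresponding to 21 | COC#C[C@H](c1ccc(OC)c(OC)c1)[C@@H](CO[Si](C)(C)C(C)(C)C)/C(CO)=C\c1ccco1
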